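Everything rests on removing the three ring B oxygens at once: the target is traced to a 1-hydroxybicyclo[3.3.1]non-6-en-9-one that already holds the C3 nitrogen and C4 oxygen. The key step exploits the cis C6–OH/C7–C8 epoxide triad on the exo face of ring B (C1, C8, C7, C6, C5, C9): a singlet oxygen ene reaction at C6=C7 gives the C6 hydroperoxide with the alkene at C7=C8, and Ti(OiPr)4 passes the outer peroxide oxygen to that alkene. The precursor is built from L-pyroglutamate (C1 carbinol set on the lactam) by a Dieckmann closure of ring A and a 6-endo-dig closure of ring B catalysed by [(t-Bu)2(2-biphenylyl)PAu(NCMe)]SbF6; Boc removal and N-acylation finish.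

Key step: step 12

Core numbering used throughout: C1 bridgehead C–OH, C2 CH2, C3 C–N, C4 C–OH, C5 bridgehead CH, C6–C7–C8 three-carbon bridge, C9 ketone. Ring A is C1–C2–C3–C4–C5–C9; ring B is C1–C8–C7–C6–C5–C9.

Remark on C1: on ring A the C1 hydroxyl is cis to the C3 nitrogen and C4 oxygen, and the propargyl group is trans to them. Electrophilic oxygen would enter a cis-fused ring A enol derivative from the opposite face, so C1 is fixed on the lactam, where both electrophiles enter trans to the C2 ester.

Remark on protection: the cyclic carbamate is exchanged for NHBoc/OH while the molecule still carries only the robust alkene (step 11). An oxazolidinone on the final epoxy β-hydroxy ketone could only be opened by hot hydroxide, which risks retro-aldol cleavage at C5–C6 and oxirane opening. After the key step only the acid-labile Boc group has to leave.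

Step 1
Reactants: 1 methyl N-Boc-L-pyroglutamate; 2 propargyl bromide
Product: 3 1-tert-butyl 2-methyl (2S,4R)-5-oxo-4-(prop-2-yn-1-yl)pyrrolidine-1,2-dicarboxylate (trans)
Conditions: LiN(SiMe3)2 (1.05 equiv), THF, −78 °C; then 2, −78 °C
Reagents that add atoms: none
Why: Alkylation of the lactam lithium enolate, the electrophile entering trans to the C2 ester; the configuration at this carbon is provisional because it is re-enolised in step 2, so the cis epimer converges.

Step 2
Reactants: 3 trans-4-propargyl lactam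
Product: 4 1-tert-butyl 2-methyl (2S,4R)-4-hydroxy-5-oxo-4-(prop-2-yn-1-yl)pyrrolidine-1,2-dicarboxylate (OH trans to CO2Me)
Conditions: LiN(SiMe3)2 (1.2 equiv), THF, −78 °C; 2-(phenylsulfonyl)-3-phenyloxaziridine, −78 °C; AcOH
Reagents that add atoms: 2-(phenylsulfonyl)-3-phenyloxaziridine, O=S(=O)(c1ccccc1)N1OC1c1ccccc1
Why: Enolate hydroxylation with an N-sulfonyloxaziridine: oxygen should be delivered to the tetrasubstituted enolate on the face away from the C2 ester, so the hydroxyl ends trans and the propargyl group cis to CO2Me, which is the (R) carbinol needed for core C1.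

Step 3
Reactants: 4 hydroxy lactam
Product: 5 triethylsilyl ether of 4
Conditions: Et3SiOTf (1.3 equiv), 2,6-lutidine, CH2Cl2, −78 → −40 °C
Reagents that add atoms: triethylsilyl trifluoromethanesulfonate, CC[Si](CC)(CC)OS(=O)(=O)C(F)(F)F
Why: Silyl triflate silylation of a tertiary alcohol, kept cold so that the N-Boc group is not attacked; the ether keeps the C1 oxygen from lactonising onto the C4 carbonyl and from quenching the enolates of steps 5 and 7.

Step 4
Reactants: 5 silylated lactam
Product: 6 dimethyl (2S,4R)-2-[(tert-butoxycarbonyl)amino]-4-(prop-2-yn-1-yl)-4-[(triethylsilyl)oxy]pentanedioate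
Conditions: NaOMe (0.2 equiv), MeOH, 0 °C
Reagents that add atoms: methanol, CO
Why: Methanolysis of an N-acyl carbamate (imide-type activation): methoxide should attack the ring carbonyl and not the tert-butyl carbamate, opening the C–N bond to the NHBoc diester; ester exchange at the methyl ester is degenerate.

Step 5
Reactants: 6 NHBoc diester; 7 tert-butyl acetate
Product: 8 1-tert-butyl 7-methyl (4S,6R)-4-[(tert-butoxycarbonyl)amino]-3-oxo-6-(prop-2-yn-1-yl)-6-[(triethylsilyl)oxy]heptanedioate
Conditions: LiN(iPr)2 (4.2 equiv), 7 (4.4 equiv), THF, −78 °C; then 6, −78 → −45 °C; AcOH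
Reagents that add atoms: none
Why: Crossed Claisen condensation of the lithium enolate of 7 with the α-amino ester; the other methyl ester (future C9) is shielded by the fully substituted C1, and the N-lithiated carbamate protects the C3 hydrogen from epimerisation.

Step 6
Reactants: 8 β-keto ester
Product: 9 1-tert-butyl 7-methyl (3R,4S,6R)-4-[(tert-butoxycarbonyl)amino]-3-hydroxy-6-(prop-2-yn-1-yl)-6-[(triethylsilyl)oxy]heptanedioate (anti amino alcohol)
Conditions: LiAlH(OtBu)3 (2.2 equiv), EtOH, −78 °C
Reagents that add atoms: none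
Why: Chelation-controlled hydride reduction of an N-carbamoyl α-amino ketone, a reaction class that gives the anti amino alcohol; this sets core C4 as R, cis to nitrogen once ring A is closed, and the esters are not reduced at this temperature.

Step 7
Reactants: 9 anti amino alcohol
Product: 11 tert-butyl (3aS,5R,7aR)-2,6-dioxo-5-(prop-2-yn-1-yl)-5-[(triethylsilyl)oxy]octahydro-1,3-benzoxazole-7-carboxylate (ring A β-keto ester; C7 epimers/enol), via oxazolidinone diester 10 (not isolated)
Conditions: NaN(SiMe3)2 (1.1 equiv), THF, 0 °C; then NaN(SiMe3)2 (2.2 equiv), −78 → 0 °C; AcOH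
Reagents that add atoms: none
Why: The alkoxide should attack the Boc carbonyl (5-exo, tert-butoxide lost, retention at C3 and C4) to give the cis-oxazolidinone, whose tert-butyl ester enolate then closes ring A by Dieckmann condensation on the C9 methyl ester; only C5 can enolise, and the N-metalated carbamate oxygen is too poor a leaving group for β-elimination.

Step 8
Reactants: 11 ring A β-keto ester
Product: 13 (3aS,5R,7aR)-5-hydroxy-5-(prop-2-yn-1-yl)hexahydro-1,3-benzoxazole-2,6(3H)-dione, via β-keto acid 12 (not isolated)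
Conditions: CF3CO2H/CH2Cl2 (1:2), H2O (5 equiv), rt; evaporate; toluene, 60 °C
Reagents that add atoms: none
Why: Acidolysis of the tert-butyl ester and the silyl ether, then thermal decarboxylation of the β-keto acid; no stereocentre is touched because C1 is fully substituted and the oxazolidinone is acid-stable.

Step 9
Reactants: 13 α-hydroxy ketone
Product: 15 (3aS,5R,7aR)-5-(prop-2-yn-1-yl)-5,6-bis[(triethylsilyl)oxy]-3a,4,5,7a-tetrahydro-1,3-benzoxazol-2(3H)-one (C9=C5 silyl enol ether), via N-silyl enol ether 14 (not isolated)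
Conditions: Et3SiOTf (3.5 equiv), Et3N (5 equiv), CH2Cl2, −78 → −20 °C; then aq. NaHCO3, 0 °C
Reagents that add atoms: triethylsilyl trifluoromethanesulfonate, CC[Si](CC)(CC)OS(=O)(=O)C(F)(F)F
Why: Soft enolisation with silyl triflate and amine; C1 is quaternary, so only the C9=C5 enol ether can form, the tertiary hydroxyl and the carbamate N–H are silylated in the same operation, no free enolate is present that could expel the C4 oxygen, and the bicarbonate work-up hydrolyses only the labile N–Si bond.

Step 10
Reactants: 15 silyl enol ether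
Product: 17 1-hydroxybicyclo[3.3.1]non-6-en-9-one carrying the cis-fused C3–N/C4–O oxazolidinone (1R,3S,4R,5R; N equatorial on ring A; O axial), via silylated bicycle 16 (not isolated)
Conditions: [(t-Bu)2(2-biphenylyl)PAu(NCMe)]SbF6 (3 mol%), acetone, H2O (2 equiv), rt; then HF·pyridine, THF, 0 °C
Reagents that add atoms: none
Why: Carbocyclisation of a silyl enol ether onto a terminal alkyne catalysed by the cationic monovalent gold complex [(t-Bu)2(2-biphenylyl)PAu(NCMe)]SbF6 (6-endo-dig, C5 attacks the alkyne terminus C6, protodeauration leaves C6=C7); the propargyl arm can reach C5 only on the ring A face it occupies, anti to the axial C4 oxygen, so C5 follows from C1, and fluoride then frees the C1 hydroxyl.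

Step 11
Reactants: 17 bicyclic oxazolidinone
Product: 19 tert-butyl N-[(1R,3S,4R,5R)-1,4-dihydroxy-9-oxobicyclo[3.3.1]non-6-en-3-yl]carbamate, via N-Boc oxazolidinone 18 (not isolated)
Conditions: Boc2O (1.3 equiv), DMAP (0.1 equiv), MeCN, rt; then MeOH, Cs2CO3 (0.3 equiv), rt
Reagents that add atoms: di-tert-butyl dicarbonate, CC(C)(C)OC(=O)OC(=O)OC(C)(C)C
Why: N-Acylation with Boc2O makes the ring carbonyl the electrophilic one, and catalytic methoxide then opens it (oxazolidinone to NHBoc alcohol, C4 oxygen freed as dimethyl carbonate is lost); the bridged ketone cannot enolise and the tertiary hydroxyl is too hindered to be acylated.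

Step 12
Reactants: 19 NHBoc bicyclic alkene (key-step precursor)
Product: 21 tert-butyl carbamate of the isariotin core (C6 exo hydroxyl; C7–C8 exo epoxide), via C6 hydroperoxide 20 (not isolated)
Conditions: O2, tetraphenylporphyrin (1 mol%), white LED, Ti(OiPr)4 (0.3 equiv), 4 Å sieves, CH2Cl2, −20 → 0 °C
Reagents that add atoms: dioxygen, O=O
Why: The Schenck ene reaction should begin with singlet oxygen approaching C6=C7 from the exo face (the side of C9), bonding to C6 through a perepoxide-like transition state while the exo, pseudo-axial C8–H on that face is transferred, so that the C6 exo hydroperoxide forms with the alkene shifted to C7=C8. Ti(OiPr)4 then engages the hydroperoxide and the terminal peroxide oxygen is delivered to C7=C8 from the face of the C6 oxygen, the closest known reaction type being the one-pot photooxygenation/Ti(OiPr)4 hydroxy-epoxidation of alkenes that carry allylic hydrogens. The oxirane closes in a 3-exo fashion as the O–O bond breaks, which leaves the proximal oxygen as the C6 hydroxyl. C6 is set by exo attack, since ring A with its endo C3–H blocks the other face of ring B, and C7 and C8 are set by delivery from the oxygen already on C6. The selectivity needed is regiochemical, and the skeleton secures it: the only other allylic hydrogen sits on bridgehead C5, lies near the nodal plane of the alkene and could only give a bridgehead C5=C6 alkene (Bredt's rule). No second alkene is present and the C9 ketone, flanked by two bridgeheads, cannot enolise.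

Step 13
Reactants: 21 Boc-protected core
Product: 22 ammonium trifluoroacetate of the isariotin core amine
Conditions: CF3CO2H/CH2Cl2 (1:4), 0 °C, 30 min; evaporate
Reagents that add atoms: trifluoroacetic acid, OC(=O)C(F)(F)F
Why: Acidolysis of the tert-butyl carbamate (isobutene and CO2 lost); the oxirane is secondary, flanked by oxygenated carbons and screened on its rear (endo) face, so brief cold acid should leave it intact.

Step 14
Reactants: 23 δ-decalactone
Product: 24 6-pentyltetrahydro-2H-pyran-2-ol (lactol, racemic)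
Conditions: iBu2AlH (1.1 equiv), CH2Cl2, −78 °C; aq. potassium sodium tartrate
Reagents that add atoms: none
Why: Half-reduction of a lactone to the lactol at low temperature, where the tetrahedral aluminate does not collapse.

Step 15
Reactants: 24 lactol; 25 tert-butyl (triphenylphosphoranylidene)acetate
Product: 26 tert-butyl (E)-7-hydroxydodec-2-enoate
Conditions: toluene, 80 °C
Reagents that add atoms: none
Why: Wittig olefination of the open hydroxy aldehyde form of the lactol by a stabilised ylide, E-selective; the neutral medium avoids oxa-Michael closure of the hydroxy enoate.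

Step 16
Reactants: 26 hydroxy enoate
Product: 27 tert-butyl (E)-7-oxododec-2-enoate
Conditions: Dess–Martin periodinane, NaHCO3, CH2Cl2, rt
Reagents that add atoms: none
Why: Dess–Martin oxidation of the secondary alcohol to the ketone; the racemic carbinol centre disappears and the enoate is untouched.

Step 17
Reactants: 27 keto enoate
Product: 28 (E)-7-oxododec-2-enoic acid
Conditions: CF3CO2H/CH2Cl2 (1:3), rt
Reagents that add atoms: none
Why: Acidolysis of the tert-butyl ester with loss of isobutene; no base is used, so the (E)-enoate can neither isomerise nor undergo conjugate addition.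

Step 18
Reactants: 22 core ammonium trifluoroacetate; 28 (E)-7-oxododec-2-enoic acid
Product: 30 target, via benzotriazolyl ester 29 (not isolated)
Conditions: iPrN=C=NiPr, 1-hydroxybenzotriazole, iPr2NEt (1.1 equiv), DMF, 0 °C → rt
Reagents that add atoms: none
Why: Carbodiimide/hydroxybenzotriazole amide coupling; the amine freed by iPr2NEt should be acylated far faster than the three hydroxyl groups, and no stereocentre is touched.

Compound list

1 | 1-tert-butyl 2-methyl (2S)-5-oxopyrrolidine-1,2-dicarboxylate (methyl N-Boc-L-pyroglutamate) | COC(=O)[C@@H]1CCC(=O)N1C(=O)OC(C)(C)C | starting material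
2 | propargyl bromide (3-bromoprop-1-yne) | C#CCBr | starting material
3 | 1-tert-butyl 2-methyl (2S,4R)-5-oxo-4-(prop-2-yn-1-yl)pyrrolidine-1,2-dicarboxylate (trans; the cis epimer converges in step 2) | COC(=O)[C@@H]1C[C@@H](CC#C)C(=O)N1C(=O)OC(C)(C)C | intermediate
4 | 1-tert-butyl 2-methyl (2S,4R)-4-hydroxy-5-oxo-4-(prop-2-yn-1-yl)pyrrolidine-1,2-dicarboxylate (OH trans to CO2Me) | COC(=O)[C@@H]1C[C@](O)(CC#C)C(=O)N1C(=O)OC(C)(C)C | intermediate
5 | 1-tert-butyl 2-methyl (2S,4R)-5-oxo-4-(prop-2-yn-1-yl)-4-[(triethylsilyl)oxy]pyrrolidine-1,2-dicarboxylate | COC(=O)[C@@H]1C[C@](O[Si](CC)(CC)CC)(CC#C)C(=O)N1C(=O)OC(C)(C)C | intermediate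
6 | dimethyl (2S,4R)-2-[(tert-butoxycarbonyl)amino]-4-(prop-2-yn-1-yl)-4-[(triethylsilyl)oxy]pentanedioate | COC(=O)[C@@H](NC(=O)OC(C)(C)C)C[C@](O[Si](CC)(CC)CC)(CC#C)C(=O)OC | intermediate
7 | tert-butyl acetate | CC(=O)OC(C)(C)C | starting material
8 | 1-tert-butyl 7-methyl (4S,6R)-4-[(tert-butoxycarbonyl)amino]-3-oxo-6-(prop-2-yn-1-yl)-6-[(triethylsilyl)oxy]heptanedioate | CC(C)(C)OC(=O)CC(=O)[C@@H](NC(=O)OC(C)(C)C)C[C@](O[Si](CC)(CC)CC)(CC#C)C(=O)OC | intermediate
9 | 1-tert-butyl 7-methyl (3R,4S,6R)-4-[(tert-butoxycarbonyl)amino]-3-hydroxy-6-(prop-2-yn-1-yl)-6-[(triethylsilyl)oxy]heptanedioate | CC(C)(C)OC(=O)C[C@@H](O)[C@@H](NC(=O)OC(C)(C)C)C[C@](O[Si](CC)(CC)CC)(CC#C)C(=O)OC | intermediate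
10 | methyl (2R)-2-{[(4S,5R)-5-(2-tert-butoxy-2-oxoethyl)-2-oxo-1,3-oxazolidin-4-yl]methyl}-2-[(triethylsilyl)oxy]pent-4-ynoate (cis-oxazolidinone diester) | CC(C)(C)OC(=O)C[C@H]1OC(=O)N[C@H]1C[C@](O[Si](CC)(CC)CC)(CC#C)C(=O)OC | intermediate
11 | tert-butyl (3aS,5R,7aR)-2,6-dioxo-5-(prop-2-yn-1-yl)-5-[(triethylsilyl)oxy]octahydro-1,3-benzoxazole-7-carboxylate (C7 epimers and enol) | O=C1N[C@H]2C[C@](O[Si](CC)(CC)CC)(CC#C)C(=O)C(C(=O)OC(C)(C)C)[C@H]2O1 | intermediate
12 | (3aS,5R,7aR)-5-hydroxy-2,6-dioxo-5-(prop-2-yn-1-yl)octahydro-1,3-benzoxazole-7-carboxylic acid | O=C1N[C@H]2C[C@](O)(CC#C)C(=O)C(C(=O)O)[C@H]2O1 | intermediate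
13 | (3aS,5R,7aR)-5-hydroxy-5-(prop-2-yn-1-yl)hexahydro-1,3-benzoxazole-2,6(3H)-dione | O=C1N[C@H]2C[C@](O)(CC#C)C(=O)C[C@H]2O1 | intermediate
14 | (3aS,5R,7aR)-5-(prop-2-yn-1-yl)-3-(triethylsilyl)-5,6-bis[(triethylsilyl)oxy]-3a,4,5,7a-tetrahydro-1,3-benzoxazol-2(3H)-one | O=C1N([Si](CC)(CC)CC)[C@H]2C[C@](O[Si](CC)(CC)CC)(CC#C)C(O[Si](CC)(CC)CC)=C[C@H]2O1 | intermediate
15 | (3aS,5R,7aR)-5-(prop-2-yn-1-yl)-5,6-bis[(triethylsilyl)oxy]-3a,4,5,7a-tetrahydro-1,3-benzoxazol-2(3H)-one | O=C1N[C@H]2C[C@](O[Si](CC)(CC)CC)(CC#C)C(O[Si](CC)(CC)CC)=C[C@H]2O1 | intermediate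
16 | 1-[(triethylsilyl)oxy]bicyclo[3.3.1]non-6-en-9-one with cis-fused C3–N/C4–O oxazolidinone (1R,3S,4R,5R) | O=C1N[C@H]2C[C@@]3(O[Si](CC)(CC)CC)C(=O)[C@H](C=CC3)[C@H]2O1 | intermediate
17 | 1-hydroxybicyclo[3.3.1]non-6-en-9-one with cis-fused C3–N/C4–O oxazolidinone (1R,3S,4R,5R) | O=C1N[C@H]2C[C@@]3(O)C(=O)[C@H](C=CC3)[C@H]2O1 | intermediate
18 | N-Boc derivative of 17 | O=C1N(C(=O)OC(C)(C)C)[C@H]2C[C@@]3(O)C(=O)[C@H](C=CC3)[C@H]2O1 | intermediate
19 | tert-butyl N-[(1R,3S,4R,5R)-1,4-dihydroxy-9-oxobicyclo[3.3.1]non-6-en-3-yl]carbamate (key-step precursor) | CC(C)(C)OC(=O)N[C@H]1C[C@@]2(O)C(=O)[C@H](C=CC2)[C@H]1O | intermediate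
20 | C6 exo hydroperoxide of 19 with the alkene at C7=C8 | CC(C)(C)OC(=O)N[C@H]1C[C@@]2(O)C(=O)[C@H]([C@H](OO)C=C2)[C@H]1O | intermediate
21 | tert-butyl carbamate of the isariotin core: 1,4,6-trihydroxy-7,8-epoxybicyclo[3.3.1]nonan-9-one, C6 hydroxyl and epoxide exo (key-step product) | CC(C)(C)OC(=O)N[C@H]1C[C@@]2(O)C(=O)[C@H]([C@H](O)[C@@H]3O[C@@H]32)[C@H]1O | intermediate
22 | ammonium trifluoroacetate of the core amine | [NH3+][C@H]1C[C@@]2(O)C(=O)[C@H]([C@H](O)[C@@H]3O[C@@H]32)[C@H]1O.[O-]C(=O)C(F)(F)F | intermediate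
23 | δ-decalactone (6-pentyltetrahydro-2H-pyran-2-one, racemic) | CCCCCC1CCCC(=O)O1 | starting material
24 | 6-pentyltetrahydro-2H-pyran-2-ol | CCCCCC1CCCC(O)O1 | intermediate
25 | tert-butyl (triphenylphosphoranylidene)acetate | CC(C)(C)OC(=O)C=P(c1ccccc1)(c1ccccc1)c1ccccc1 | starting material
26 | tert-butyl (E)-7-hydroxydodec-2-enoate | CCCCCC(O)CCC/C=C/C(=O)OC(C)(C)C | intermediate
27 | tert-butyl (E)-7-oxododec-2-enoate | CCCCCC(=O)CCC/C=C/C(=O)OC(C)(C)C | intermediate
28 | (E)-7-oxododec-2-enoic acid | CCCCCC(=O)CCC/C=C/C(=O)O | intermediate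
29 | 1H-benzotriazol-1-yl (E)-7-oxododec-2-enoate | CCCCCC(=O)CCC/C=C/C(=O)On1nnc2ccccc12 | intermediate
30 | (E)-7-oxododec-2-enamide of the C3 amine of the core | CCCCCC(=O)CCC/C=C/C(=O)N[C@H]1C[C@@]2(O)C(=O)[C@H]([C@H](O)[C@@H]3O[C@@H]32)[C@H]1O | target

Total step count: 18 (13 on the core line, 4 for the acid, 1 coupling).
Longest linear sequence: 14 steps (steps 1–13, then step 18).

Steps most likely to fail

Step 12 (key step). The ene reaction of the 1,2-disubstituted ring B alkene may be slow, so that sensitiser bleaching and over-oxidation compete, or oxygen transfer may stall because the diol and the carbamate occupy Ti(OiPr)4. The fallback sets out from 17, whose oxazolidinone tolerates a silyl triflate better than a tert-butyl carbamate does, and returns at 21.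
- Dimethyldioxirane in acetone at 0 °C should epoxidise the exo face to the 6,7-exo-epoxide F1.
- Me3SiOTf (4 equiv)/DBU in toluene (−78 → 0 °C) should isomerise it to the N,O,O-tris(trimethylsilyl) allylic ether F2: the silyl-activated oxirane opens at C7 and the base removes a C8 hydrogen, C5 being a bridgehead.
- Aqueous NaHCO3 work-up hydrolyses the N–Si bond and leaves the bis(trimethylsilyl) ether F3.
- Boc2O/DMAP in MeCN then acylates nitrogen only, both hydroxyls being masked, and gives the N-Boc oxazolidinone F4.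
- Cs2CO3 in methanol, finished with citric acid, opens the ring and removes both silyl ethers to give the allylic alcohol F5 (C6 exo hydroxyl, C7=C8).
- VO(acac)2/t-BuOOH in CH2Cl2 at 0 °C then delivers oxygen syn to the pseudo-axial C6 hydroxyl and gives 21.

Step 2. Enolisation at the now tertiary lactam α-carbon may be incomplete, the enolate may add to the sulfonimine by-product, or facial selectivity may erode. The fallback sets out from 3 and returns at 4. LiN(SiMe3)2 followed by Et3SiCl should give the triethylsilyl ketene N,O-acetal F6. Dimethyldioxirane at −78 °C should oxidise this neutral enol silane on the face away from the C2 ester (Rubottom-type oxidation), and hydrolytic work-up gives 4.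

Step 4. Methoxide may attack the carbamate carbonyl (loss of Boc), or the C2 centre may epimerise before the ring opens, because the ring carbonyl is neopentyl-like. The fallback sets out from 5 and returns at 6. LiOH/H2O2 in THF/water at 0 °C (hydroperoxide anion, which cleaves hindered imides at the acyl carbonyl) with Na2SO3 work-up should give the carboxylic acid F7. Me3SiCHN2 in methanol/toluene then gives 6; a methyl ester that was also saponified is re-formed in the same operation.

Further compounds

F1 | step 12 | 6,7-exo-epoxide of 17 (1-hydroxy-6,7-epoxybicyclo[3.3.1]nonan-9-one with the C3,C4 oxazolidinone) | O=C1N[C@H]2C[C@@]3(O)C(=O)[C@H]([C@@H]4O[C@@H]4C3)[C@H]2O1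
F2 | step 12 | N,O,O-tris(trimethylsilyl) derivative of the C6 exo allylic alcohol (C7=C8) with the C3,C4 oxazolidinone | O=C1N([Si](C)(C)C)[C@H]2C[C@@]3(O[Si](C)(C)C)C(=O)[C@H]([C@H](O[Si](C)(C)C)C=C3)[C@H]2O1
F3 | step 12 | C1,C6-bis(trimethylsilyl) ether of the C6 exo allylic alcohol (C7=C8) with the free N–H oxazolidinone | O=C1N[C@H]2C[C@@]3(O[Si](C)(C)C)C(=O)[C@H]([C@H](O[Si](C)(C)C)C=C3)[C@H]2O1
F4 | step 12 | N-Boc derivative of F3 | O=C1N(C(=O)OC(C)(C)C)[C@H]2C[C@@]3(O[Si](C)(C)C)C(=O)[C@H]([C@H](O[Si](C)(C)C)C=C3)[C@H]2O1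
F5 | step 12 | tert-butyl carbamate of 1,4,6-trihydroxybicyclo[3.3.1]non-7-en-9-one (C6 hydroxyl exo) | CC(C)(C)OC(=O)N[C@H]1C[C@@]2(O)C(=O)[C@H]([C@H](O)C=C2)[C@H]1O
F6 | step 2 | 1-tert-butyl 2-methyl (2S)-4-(prop-2-yn-1-yl)-5-[(triethylsilyl)oxy]-2,3-dihydro-1H-pyrrole-1,2-dicarboxylate | COC(=O)[C@@H]1CC(CC#C)=C(O[Si](CC)(CC)CC)N1C(=O)OC(C)(C)C
F7 | step 4 | (2R,4S)-4-[(tert-butoxycarbonyl)amino]-5-methoxy-5-oxo-2-(prop-2-yn-1-yl)-2-[(triethylsilyl)oxy]pentanoic acid | COC(=O)[C@@H](NC(=O)OC(C)(C)C)C[C@](O[Si](CC)(CC)CC)(CC#C)C(=O)O
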